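**Retrosynthetic overview**
- The acetate, the angelate and the enal are installed last on a bicyclic hydroxy lactone.
- Both rings form in one operation from an acyclic aldehyde/allylic bromide: the six-membered carbocycle closes first by intramolecular In-mediated Barbier allylation (C7–C8), then the cis-fused α-methylene lactone closes by lactonisation.
- The acyclic precursor is cut at C6–C7 (Stille acylation, then Felkin–Anh reduction for C6) and at C5–C10 (ester link, then Ireland–Claisen rearrangement for C5 and the quaternary C10).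
- This leaves three fragments of similar size: fragment A (C1, C2, C8–C10, C14) from (R)-glyceraldehyde acetonide, fragment B (C3–C6, C15) from itaconic anhydride, fragment C (C7, C11–C13) from methyl acrylate; angelic acid is the fourth building block.

Assumption: skeleton atoms carry elemanolide numbers (C1=C2 vinyl and C14 methyl on C10; C3H2=C4(C15) on C5; ring C5–C10; C11(=C13H2)–C12(=O)–O–C8), and (R)-glyceraldehyde acetonide is bought as such. TBS = tert-butyldimethylsilyl, TBDPS = tert-butyldiphenylsilyl. The stereochemical outcomes of steps 15, 17 and 22 are predictions from transition-state models, not established results.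

**Step 1**
Reactants: 1 (R)-2,2-dimethyl-1,3-dioxolane-4-carbaldehyde
Product: 2 1-[(4R)-2,2-dimethyl-1,3-dioxolan-4-yl]ethan-1-ol (both carbinol epimers)
Conditions: MeMgBr, THF, −78 °C
Reagents that add atoms: methylmagnesium bromide, C[Mg]Br
Why: Grignard addition to the aldehyde brings in C14; the new carbinol centre is erased in step 2 and C9 is untouched.

**Step 2**
Reactants: 2 1-[(4R)-2,2-dimethyl-1,3-dioxolan-4-yl]ethan-1-ol
Product: 3 1-[(4R)-2,2-dimethyl-1,3-dioxolan-4-yl]ethan-1-one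
Conditions: Dess–Martin periodinane, NaHCO3, CH2Cl2, 0 °C → rt
Reagents that add atoms: none
Why: Dess–Martin oxidation under buffered, non-basic conditions gives the α-alkoxy methyl ketone without epimerising C9.

**Step 3**
Reactants: 3 1-[(4R)-2,2-dimethyl-1,3-dioxolan-4-yl]ethan-1-one
Product: 4 methyl (2E)-3-[(4S)-2,2-dimethyl-1,3-dioxolan-4-yl]but-2-enoate
Conditions: Ph3P=CHCO2Me, toluene, 90 °C
Reagents that add atoms: methyl (triphenylphosphoranylidene)acetate, COC(=O)C=P(c1ccccc1)(c1ccccc1)c1ccccc1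
Why: Wittig olefination with a stabilised ylide gives the (E)-trisubstituted enoate (ester trans to the dioxolane) under neutral conditions that leave C9 intact.

**Step 4**
Reactants: 4 methyl (2E)-3-[(4S)-2,2-dimethyl-1,3-dioxolan-4-yl]but-2-enoate
Product: 5 (2E)-3-[(4S)-2,2-dimethyl-1,3-dioxolan-4-yl]but-2-en-1-ol (fragment A)
Conditions: iBu2AlH, CH2Cl2, −78 °C
Reagents that add atoms: none
Why: 1,2-reduction of the enoate by iBu2AlH gives the allylic alcohol with the alkene geometry retained.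

**Step 5**
Reactants: 6 itaconic anhydride
Product: 7 4-(allyloxy)-2-methylidene-4-oxobutanoic acid
Conditions: allyl alcohol, toluene, 60 °C
Reagents that add atoms: allyl alcohol, C=CCO
Why: alcoholysis of the anhydride occurs at the non-conjugated, more electrophilic carbonyl, leaving the conjugated acid (C15) free.

**Step 6**
Reactants: 7 4-(allyloxy)-2-methylidene-4-oxobutanoic acid
Product: 9 allyl 3-(hydroxymethyl)but-3-enoate, via mixed carbonic anhydride 8 (not isolated)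
Conditions: iBuOCOCl, N-methylmorpholine, THF, −15 °C; then NaBH4, H2O, 0 °C
Reagents that add atoms: none
Why: mixed-anhydride activation followed by NaBH4 reduction converts only the free acid into the primary allylic alcohol, the allyl ester being inert.

**Step 7**
Reactants: 9 allyl 3-(hydroxymethyl)but-3-enoate
Product: 10 allyl 3-{[(tert-butyldiphenylsilyl)oxy]methyl}but-3-enoate
Conditions: tBuPh2SiCl, imidazole, CH2Cl2, rt
Reagents that add atoms: tert-butyl(chloro)diphenylsilane, CC(C)(C)[Si](Cl)(c1ccccc1)c1ccccc1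
Why: silylation of the primary alcohol masks C15–OH with a group that survives base, acid and mild fluoride treatment.

**Step 8**
Reactants: 10 allyl 3-{[(tert-butyldiphenylsilyl)oxy]methyl}but-3-enoate
Product: 11 3-{[(tert-butyldiphenylsilyl)oxy]methyl}but-3-enoic acid (fragment B)
Conditions: Pd(PPh3)4 (cat.), morpholine, THF, rt
Reagents that add atoms: none
Why: Tsuji–Trost allyl transfer to morpholine frees the acid under neutral conditions, so the β,γ-alkene does not move into conjugation.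

**Step 9**
Reactants: 12 methyl acrylate
Product: 13 methyl 2-(hydroxymethyl)acrylate
Conditions: aq. CH2O, 1,4-diazabicyclo[2.2.2]octane (cat.), 1,4-dioxane/H2O, rt
Reagents that add atoms: formaldehyde, C=O
Why: Morita–Baylis–Hillman reaction attaches C13 to the acrylate α-carbon.

**Step 10**
Reactants: 13 methyl 2-(hydroxymethyl)acrylate
Product: 14 methyl 2-{[(tert-butyldimethylsilyl)oxy]methyl}acrylate
Conditions: tBuMe2SiCl, imidazole, CH2Cl2, rt
Reagents that add atoms: tert-butyl(chloro)dimethylsilane, CC(C)(C)[Si](C)(C)Cl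
Why: silylation protects the allylic alcohol before halogenation.

**Step 11**
Reactants: 14 methyl 2-{[(tert-butyldimethylsilyl)oxy]methyl}acrylate
Product: 15 methyl 2,3-dibromo-2-{[(tert-butyldimethylsilyl)oxy]methyl}propanoate (racemic)
Conditions: Br2, NaHCO3, CH2Cl2, 0 °C
Reagents that add atoms: bromine, BrBr
Why: electrophilic addition of bromine to the acrylate gives the vicinal dibromide.

**Step 12**
Reactants: 15 methyl 2,3-dibromo-2-{[(tert-butyldimethylsilyl)oxy]methyl}propanoate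
Product: 16 methyl (2E)-3-bromo-2-{[(tert-butyldimethylsilyl)oxy]methyl}acrylate
Conditions: 1,8-diazabicyclo[5.4.0]undec-7-ene, CH2Cl2, 0 °C → rt
Reagents that add atoms: none
Why: E2 dehydrobromination removes the acidic CH2Br proton through the conformer with C3–Br anti to the ester, giving the (E)-bromide (Br trans to CO2Me); the minor (Z)-isomer is removed by chromatography.

**Step 13**
Reactants: 16 methyl (2E)-3-bromo-2-{[(tert-butyldimethylsilyl)oxy]methyl}acrylate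
Product: 17 methyl (2E)-2-{[(tert-butyldimethylsilyl)oxy]methyl}-3-(tributylstannyl)acrylate (fragment C)
Conditions: Bu3SnSnBu3, Pd(PPh3)4 (cat.), toluene, 100 °C
Reagents that add atoms: hexabutylditin, CCCC[Sn](CCCC)(CCCC)[Sn](CCCC)(CCCC)CCCC
Why: Pd-catalysed stannylation of the vinyl bromide proceeds with retention of alkene geometry.

**Step 14**
Reactants: 5 (2E)-3-[(4S)-2,2-dimethyl-1,3-dioxolan-4-yl]but-2-en-1-ol (fragment A); 11 3-{[(tert-butyldiphenylsilyl)oxy]methyl}but-3-enoic acid (fragment B)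
Product: 18 (2E)-3-[(4S)-2,2-dimethyl-1,3-dioxolan-4-yl]but-2-en-1-yl 3-{[(tert-butyldiphenylsilyl)oxy]methyl}but-3-enoate
Conditions: DCC, 4-(dimethylamino)pyridine (cat.), CH2Cl2, 0 °C → rt
Reagents that add atoms: none
Why: Steglich esterification joins fragments A and B through the O–C2 bond that the Claisen rearrangement will turn into the C5–C10 bond.

**Step 15**
Reactants: 18 allylic ester of fragments A and B
Product: 21 (2S,3S)-2-{3-[(tert-butyldiphenylsilyl)oxy]prop-1-en-2-yl}-3-[(4S)-2,2-dimethyl-1,3-dioxolan-4-yl]-3-methylpent-4-enoic acid, via silyl ketene acetal 19 (not isolated), via trimethylsilyl ester 20 (not isolated)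
Conditions: LiN(iPr)2, THF, −78 °C; Me3SiCl, Et3N, −78 °C → rt; aq. NH4Cl
Reagents that add atoms: none
Why: Ireland–Claisen rearrangement of the kinetic enolate (C4 cis to the allylic oxygen) and the (E)-alkene through a chair sets C5 against C10, and bond formation anti to the dioxolane C9–O bond (H9 turned toward the C14 methyl to avoid A(1,2) strain) sets C10 against C9; the minor diastereomer is separated.

**Step 16**
Reactants: 21 Claisen acid; 17 vinylstannane (fragment C)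
Product: 23 methyl (2E,5S,6S)-2-{[(tert-butyldimethylsilyl)oxy]methyl}-5-{3-[(tert-butyldiphenylsilyl)oxy]prop-1-en-2-yl}-6-[(4S)-2,2-dimethyl-1,3-dioxolan-4-yl]-6-methyl-4-oxoocta-2,7-dienoate, via acid chloride 22 (not isolated)
Conditions: 1-chloro-N,N,2-trimethylprop-1-en-1-amine, CH2Cl2, 0 °C; then 17, Pd2(dba)3 (cat.), tri(2-furyl)phosphine, THF, rt
Reagents that add atoms: none
Why: neutral acid chloride formation and Stille acylation create the C6–C7 bond with retention of the stannane geometry (C6 trans to CO2Me) and without base that could epimerise C5.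

**Step 17**
Reactants: 23 enone
Product: 24 methyl (2E,4R,5S,6S)-2-{[(tert-butyldimethylsilyl)oxy]methyl}-5-{3-[(tert-butyldiphenylsilyl)oxy]prop-1-en-2-yl}-6-[(4S)-2,2-dimethyl-1,3-dioxolan-4-yl]-4-hydroxy-6-methylocta-2,7-dienoate
Conditions: NaBH4, CeCl3·7H2O, MeOH, −78 °C
Reagents that add atoms: none
Why: Luche 1,2-reduction under Felkin–Anh control (hydride anti to the quaternary C10 substituent on C5) sets C6 so that C6–O and the C5 side chain end up cis on the ring.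

**Step 18**
Reactants: 24 C6 allylic alcohol
Product: 25 methyl (2E,4R,5S,6S)-4-[(tert-butyldimethylsilyl)oxy]-2-{[(tert-butyldimethylsilyl)oxy]methyl}-5-{3-[(tert-butyldiphenylsilyl)oxy]prop-1-en-2-yl}-6-[(4S)-2,2-dimethyl-1,3-dioxolan-4-yl]-6-methylocta-2,7-dienoate
Conditions: tBuMe2SiOTf, 2,6-lutidine, CH2Cl2, −78 → 0 °C
Reagents that add atoms: tert-butyldimethylsilyl trifluoromethanesulfonate, CC(C)(C)[Si](C)(C)OS(=O)(=O)C(F)(F)F
Why: silylation turns C6–OH into a poor leaving group, so the later allylmetal cannot undergo 1,4-elimination.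

**Step 19**
Reactants: 25 tris-silyl ether
Product: 26 methyl (2E,4R,5S,6S)-4-[(tert-butyldimethylsilyl)oxy]-5-{3-[(tert-butyldiphenylsilyl)oxy]prop-1-en-2-yl}-6-[(4S)-2,2-dimethyl-1,3-dioxolan-4-yl]-2-(hydroxymethyl)-6-methylocta-2,7-dienoate
Conditions: HF·pyridine, pyridine, THF, 0 °C
Reagents that add atoms: none
Why: buffered HF·pyridine cleaves the unhindered primary TBS ether at C13 much faster than the hindered secondary TBS ether, the TBDPS ether or the acetonide.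

**Step 20**
Reactants: 26 C13 allylic alcohol
Product: 27 methyl (2Z,4R,5S,6S)-2-(bromomethyl)-4-[(tert-butyldimethylsilyl)oxy]-5-{3-[(tert-butyldiphenylsilyl)oxy]prop-1-en-2-yl}-6-[(4S)-2,2-dimethyl-1,3-dioxolan-4-yl]-6-methylocta-2,7-dienoate
Conditions: CBr4, PPh3, CH2Cl2, 0 °C
Reagents that add atoms: carbon tetrabromide, BrC(Br)(Br)Br
Why: Appel bromination of the primary allylic alcohol gives the 2-(bromomethyl)enoate without touching the alkene geometry.

**Step 21**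
Reactants: 27 allylic bromide
Product: 28 methyl (2Z,4R,5S,6S,7S)-2-(bromomethyl)-4-[(tert-butyldimethylsilyl)oxy]-5-{3-[(tert-butyldiphenylsilyl)oxy]prop-1-en-2-yl}-6-ethenyl-7,8-dihydroxy-6-methyloct-2-enoate
Conditions: AcOH/THF/H2O (3:1:1), 35 °C
Reagents that add atoms: none
Why: mild acid hydrolysis removes the terminal acetonide while the hindered secondary TBS ether, the TBDPS ether and the primary allylic bromide survive.

**Step 22**
Reactants: 28 C8,C9 diol
Product: 31 (5S,6S,7S,8R,9S,10S)-6-[(tert-butyldimethylsilyl)oxy]-15-[(tert-butyldiphenylsilyl)oxy]-9-hydroxyelema-1,3,11(13)-trien-12,8-olide, via hydroxy aldehyde 29 (not isolated), via hydroxy ester 30 (not isolated)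
Conditions: 2,2,6,6-tetramethylpiperidin-1-oxyl (cat.), PhI(OAc)2, CH2Cl2, rt; then In powder, THF/H2O (3:1), rt, high dilution
Reagents that add atoms: none
Why: selective oxidation of the primary alcohol, then intramolecular In-mediated Barbier allylation through a chair with the C6 and C9 oxygens equatorial and the (Z)-allylindium adding syn, gives C7–C11 trans to C6–O and C8–O cis to both C7–C11 and C9–OH; the cis hydroxy ester lactonises.

**Step 23**
Reactants: 31 C9 hydroxy lactone; 32 angelic acid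
Product: 34 (5S,6S,7S,8R,9S,10S)-9-(angeloyloxy)-6-[(tert-butyldimethylsilyl)oxy]-15-[(tert-butyldiphenylsilyl)oxy]elema-1,3,11(13)-trien-12,8-olide, via mixed anhydride 33 (not isolated)
Conditions: 2,4,6-trichlorobenzoyl chloride, Et3N, toluene, rt; then 31, 80 °C
Reagents that add atoms: none
Why: Yamaguchi-type esterification through the mixed anhydride acylates the hindered C9–OH without a nucleophilic catalyst, which keeps the (Z)-geometry of the angelate.

**Step 24**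
Reactants: 34 angelate bis-silyl ether
Product: 35 (5S,6S,7R,8R,9S,10S)-9-(angeloyloxy)-6,15-dihydroxyelema-1,3,11(13)-trien-12,8-olide
Conditions: HF·pyridine, THF, 0 °C → rt
Reagents that add atoms: none
Why: acidic fluoride removes both silyl ethers without attacking the esters, the lactone or the Michael acceptors.

**Step 25**
Reactants: 35 C6,C15 diol
Product: 36 (5R,6S,7R,8R,9S,10S)-9-(angeloyloxy)-6-hydroxy-15-oxoelema-1,3,11(13)-trien-12,8-olide
Conditions: MnO2, CH2Cl2, rt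
Reagents that add atoms: none
Why: MnO2 oxidises only the allylic primary alcohol, giving the 2-substituted acrolein and leaving the secondary C6–OH.

**Step 26**
Reactants: 36 C6 hydroxy enal
Product: 37 (5R,6S,7R,8R,9S,10S)-6-acetoxy-9-(angeloyloxy)-15-oxoelema-1,3,11(13)-trien-12,8-olide (target)
Conditions: Ac2O, pyridine, 4-(dimethylamino)pyridine (cat.), CH2Cl2, 0 °C → rt
Reagents that add atoms: acetic anhydride, CC(=O)OC(C)=O
Why: acetylation of the remaining secondary alcohol completes the target with no stereocentre involved.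

**Compound list**
1 | (R)-2,2-dimethyl-1,3-dioxolane-4-carbaldehyde ((R)-glyceraldehyde acetonide) | O=C[C@H]1COC(C)(C)O1 | starting material
2 | 1-[(4R)-2,2-dimethyl-1,3-dioxolan-4-yl]ethan-1-ol, both carbinol epimers | CC(O)[C@H]1COC(C)(C)O1 | intermediate
3 | 1-[(4R)-2,2-dimethyl-1,3-dioxolan-4-yl]ethan-1-one | CC(=O)[C@H]1COC(C)(C)O1 | intermediate
4 | methyl (2E)-3-[(4S)-2,2-dimethyl-1,3-dioxolan-4-yl]but-2-enoate | COC(=O)/C=C(\C)[C@H]1COC(C)(C)O1 | intermediate
5 | (2E)-3-[(4S)-2,2-dimethyl-1,3-dioxolan-4-yl]but-2-en-1-ol (fragment A) | OC/C=C(\C)[C@H]1COC(C)(C)O1 | intermediate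
6 | itaconic anhydride (3-methylideneoxolane-2,5-dione) | C=C1CC(=O)OC1=O | starting material
7 | 4-(allyloxy)-2-methylidene-4-oxobutanoic acid | C=CCOC(=O)CC(=C)C(=O)O | intermediate
8 | mixed isobutyl carbonic anhydride of 7 | C=CCOC(=O)CC(=C)C(=O)OC(=O)OCC(C)C | intermediate
9 | allyl 3-(hydroxymethyl)but-3-enoate | C=CCOC(=O)CC(=C)CO | intermediate
10 | allyl 3-{[(tert-butyldiphenylsilyl)oxy]methyl}but-3-enoate | C=CCOC(=O)CC(=C)CO[Si](c1ccccc1)(c1ccccc1)C(C)(C)C | intermediate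
11 | 3-{[(tert-butyldiphenylsilyl)oxy]methyl}but-3-enoic acid (fragment B) | OC(=O)CC(=C)CO[Si](c1ccccc1)(c1ccccc1)C(C)(C)C | intermediate
12 | methyl acrylate | C=CC(=O)OC | starting material
13 | methyl 2-(hydroxymethyl)acrylate | C=C(CO)C(=O)OC | intermediate
14 | methyl 2-{[(tert-butyldimethylsilyl)oxy]methyl}acrylate | C=C(CO[Si](C)(C)C(C)(C)C)C(=O)OC | intermediate
15 | methyl 2,3-dibromo-2-{[(tert-butyldimethylsilyl)oxy]methyl}propanoate (racemic) | COC(=O)C(Br)(CBr)CO[Si](C)(C)C(C)(C)C | intermediate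
16 | methyl (2E)-3-bromo-2-{[(tert-butyldimethylsilyl)oxy]methyl}acrylate | COC(=O)/C(CO[Si](C)(C)C(C)(C)C)=C/Br | intermediate
17 | methyl (2E)-2-{[(tert-butyldimethylsilyl)oxy]methyl}-3-(tributylstannyl)acrylate (fragment C) | COC(=O)/C(CO[Si](C)(C)C(C)(C)C)=C/[Sn](CCCC)(CCCC)CCCC | intermediate
18 | (2E)-3-[(4S)-2,2-dimethyl-1,3-dioxolan-4-yl]but-2-en-1-yl 3-{[(tert-butyldiphenylsilyl)oxy]methyl}but-3-enoate | C=C(CO[Si](c1ccccc1)(c1ccccc1)C(C)(C)C)CC(=O)OC/C=C(\C)[C@H]1COC(C)(C)O1 | intermediate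
19 | O-trimethylsilyl ketene acetal of 18 (C5=C6, C4 trans to OSiMe3) | C=C(CO[Si](c1ccccc1)(c1ccccc1)C(C)(C)C)/C=C(/O[Si](C)(C)C)OC/C=C(\C)[C@H]1COC(C)(C)O1 | intermediate
20 | trimethylsilyl ester of 21 | C[Si](C)(C)OC(=O)[C@@H](C(=C)CO[Si](c1ccccc1)(c1ccccc1)C(C)(C)C)[C@](C)(C=C)[C@H]1COC(C)(C)O1 | intermediate
21 | (2S,3S)-2-{3-[(tert-butyldiphenylsilyl)oxy]prop-1-en-2-yl}-3-[(4S)-2,2-dimethyl-1,3-dioxolan-4-yl]-3-methylpent-4-enoic acid | OC(=O)[C@@H](C(=C)CO[Si](c1ccccc1)(c1ccccc1)C(C)(C)C)[C@](C)(C=C)[C@H]1COC(C)(C)O1 | intermediate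
22 | acid chloride of 21 | ClC(=O)[C@@H](C(=C)CO[Si](c1ccccc1)(c1ccccc1)C(C)(C)C)[C@](C)(C=C)[C@H]1COC(C)(C)O1 | intermediate
23 | methyl (2E,5S,6S)-2-{[(TBS)oxy]methyl}-5-{3-[(TBDPS)oxy]prop-1-en-2-yl}-6-[(4S)-2,2-dimethyl-1,3-dioxolan-4-yl]-6-methyl-4-oxoocta-2,7-dienoate | COC(=O)/C(CO[Si](C)(C)C(C)(C)C)=C/C(=O)[C@@H](C(=C)CO[Si](c1ccccc1)(c1ccccc1)C(C)(C)C)[C@](C)(C=C)[C@H]1COC(C)(C)O1 | intermediate
24 | methyl (2E,4R,5S,6S)-2-{[(TBS)oxy]methyl}-5-{3-[(TBDPS)oxy]prop-1-en-2-yl}-6-[(4S)-2,2-dimethyl-1,3-dioxolan-4-yl]-4-hydroxy-6-methylocta-2,7-dienoate | COC(=O)/C(CO[Si](C)(C)C(C)(C)C)=C/[C@@H](O)[C@@H](C(=C)CO[Si](c1ccccc1)(c1ccccc1)C(C)(C)C)[C@](C)(C=C)[C@H]1COC(C)(C)O1 | intermediate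
25 | methyl (2E,4R,5S,6S)-4-[(TBS)oxy]-2-{[(TBS)oxy]methyl}-5-{3-[(TBDPS)oxy]prop-1-en-2-yl}-6-[(4S)-2,2-dimethyl-1,3-dioxolan-4-yl]-6-methylocta-2,7-dienoate | COC(=O)/C(CO[Si](C)(C)C(C)(C)C)=C/[C@@H](O[Si](C)(C)C(C)(C)C)[C@@H](C(=C)CO[Si](c1ccccc1)(c1ccccc1)C(C)(C)C)[C@](C)(C=C)[C@H]1COC(C)(C)O1 | intermediate
26 | methyl (2E,4R,5S,6S)-4-[(TBS)oxy]-5-{3-[(TBDPS)oxy]prop-1-en-2-yl}-6-[(4S)-2,2-dimethyl-1,3-dioxolan-4-yl]-2-(hydroxymethyl)-6-methylocta-2,7-dienoate | COC(=O)/C(CO)=C/[C@@H](O[Si](C)(C)C(C)(C)C)[C@@H](C(=C)CO[Si](c1ccccc1)(c1ccccc1)C(C)(C)C)[C@](C)(C=C)[C@H]1COC(C)(C)O1 | intermediate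
27 | methyl (2Z,4R,5S,6S)-2-(bromomethyl)-4-[(TBS)oxy]-5-{3-[(TBDPS)oxy]prop-1-en-2-yl}-6-[(4S)-2,2-dimethyl-1,3-dioxolan-4-yl]-6-methylocta-2,7-dienoate | COC(=O)/C(CBr)=C/[C@@H](O[Si](C)(C)C(C)(C)C)[C@@H](C(=C)CO[Si](c1ccccc1)(c1ccccc1)C(C)(C)C)[C@](C)(C=C)[C@H]1COC(C)(C)O1 | intermediate
28 | methyl (2Z,4R,5S,6S,7S)-2-(bromomethyl)-4-[(TBS)oxy]-5-{3-[(TBDPS)oxy]prop-1-en-2-yl}-6-ethenyl-7,8-dihydroxy-6-methyloct-2-enoate | COC(=O)/C(CBr)=C/[C@@H](O[Si](C)(C)C(C)(C)C)[C@@H](C(=C)CO[Si](c1ccccc1)(c1ccccc1)C(C)(C)C)[C@](C)(C=C)[C@H](O)CO | intermediate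
29 | methyl (2Z,4R,5S,6S,7S)-2-(bromomethyl)-4-[(TBS)oxy]-5-{3-[(TBDPS)oxy]prop-1-en-2-yl}-6-ethenyl-7-hydroxy-6-methyl-8-oxooct-2-enoate | COC(=O)/C(CBr)=C/[C@@H](O[Si](C)(C)C(C)(C)C)[C@@H](C(=C)CO[Si](c1ccccc1)(c1ccccc1)C(C)(C)C)[C@](C)(C=C)[C@H](O)C=O | intermediate
30 | methyl (5S,6S,7S,8R,9S,10S)-6-[(TBS)oxy]-15-[(TBDPS)oxy]-8,9-dihydroxyelema-1,3,11(13)-trien-12-oate (open hydroxy ester of 31) | C=C[C@]1(C)[C@H](O)[C@H](O)[C@H](C(=C)C(=O)OC)[C@@H](O[Si](C)(C)C(C)(C)C)[C@H]1C(=C)CO[Si](c1ccccc1)(c1ccccc1)C(C)(C)C | intermediate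
31 | (5S,6S,7S,8R,9S,10S)-6-[(TBS)oxy]-15-[(TBDPS)oxy]-9-hydroxyelema-1,3,11(13)-trien-12,8-olide | C=C[C@]1(C)[C@H](O)[C@@H]2OC(=O)C(=C)[C@@H]2[C@@H](O[Si](C)(C)C(C)(C)C)[C@H]1C(=C)CO[Si](c1ccccc1)(c1ccccc1)C(C)(C)C | intermediate
32 | angelic acid ((Z)-2-methylbut-2-enoic acid) | C/C=C(/C)C(=O)O | starting material
33 | angelic 2,4,6-trichlorobenzoic anhydride | C/C=C(/C)C(=O)OC(=O)c1c(Cl)cc(Cl)cc1Cl | intermediate
34 | (5S,6S,7S,8R,9S,10S)-9-(angeloyloxy)-6-[(TBS)oxy]-15-[(TBDPS)oxy]elema-1,3,11(13)-trien-12,8-olide | C=C[C@]1(C)[C@H](OC(=O)/C(C)=C\C)[C@@H]2OC(=O)C(=C)[C@@H]2[C@@H](O[Si](C)(C)C(C)(C)C)[C@H]1C(=C)CO[Si](c1ccccc1)(c1ccccc1)C(C)(C)C | intermediate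
35 | (5S,6S,7R,8R,9S,10S)-9-(angeloyloxy)-6,15-dihydroxyelema-1,3,11(13)-trien-12,8-olide | C=C[C@]1(C)[C@H](OC(=O)/C(C)=C\C)[C@@H]2OC(=O)C(=C)[C@@H]2[C@@H](O)[C@H]1C(=C)CO | intermediate
36 | (5R,6S,7R,8R,9S,10S)-9-(angeloyloxy)-6-hydroxy-15-oxoelema-1,3,11(13)-trien-12,8-olide | C=C[C@]1(C)[C@H](OC(=O)/C(C)=C\C)[C@@H]2OC(=O)C(=C)[C@@H]2[C@@H](O)[C@H]1C(=C)C=O | intermediate
37 | (5R,6S,7R,8R,9S,10S)-6-acetoxy-9-(angeloyloxy)-15-oxoelema-1,3,11(13)-trien-12,8-olide (CNP0252310.2) | C=C[C@]1(C)[C@H](OC(=O)/C(C)=C\C)[C@@H]2OC(=O)C(=C)[C@@H]2[C@@H](OC(C)=O)[C@H]1C(=C)C=O | target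

**Step count**
Total: 26 steps. Longest linear sequence: 17 steps (steps 1–4, then 14–26; the same length from 6 through steps 5–8, then 14–26).

**Three steps most likely to fail**

Step 16 (acid chloride and Stille acylation). The α-branched, β,γ-unsaturated acyl chloride can lose its α-proton (ketene, conjugation, loss of the C5 configuration), and the electron-poor stannane transmetalates slowly. The fallback replaces acylation by carbonyl addition and re-oxidation. It sets out from acid 21: LiAlH4 (Et2O, 0 °C) gives primary alcohol F1, Dess–Martin periodinane gives aldehyde F2, and Nozaki–Hiyama–Kishi coupling of F2 with vinyl bromide 16 (CrCl2, NiCl2 cat., DMF) gives allylic alcohol F3 as a mixture of C6 epimers. Dess–Martin oxidation of that mixture comes back to the route at enone 23.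

Step 22 (oxidation and In-mediated ring closure). The α-hydroxy aldehyde is labile, ring closure competes with simple reduction of the bromide and with intermolecular coupling, and the facial selectivity rests on a conformational argument. The fallback replaces the metal-mediated Barbier reaction by a fluoride-triggered intramolecular Hosomi–Sakurai reaction. It sets out from bromide 27: Me3SiSiMe3 with Pd2(dba)3 (cat.) in THF gives allylsilane F4, aqueous acetic acid gives diol F5, and 2,2,6,6-tetramethylpiperidin-1-oxyl/PhI(OAc)2 gives hydroxy aldehyde F6. Bu4N[Ph3SiF2] in THF at 0 °C then closes the carbocycle to hydroxy ester 30, which lactonises; the fallback comes back at lactone 31.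

Step 23 (angelate formation). C9–OH sits next to the quaternary C10, so acylation is slow, and forcing it invites isomerisation of the angelate to the tiglate. The fallback builds the (Z)-alkene on the ester instead of transferring it. It sets out from alcohol 31: DCC and 4-(dimethylamino)pyridine with 2-[bis(2,2,2-trifluoroethoxy)phosphoryl]propanoic acid give phosphonate ester F7. Still–Gennari olefination with acetaldehyde (KN(SiMe3)2, 18-crown-6, THF, −78 °C) then gives the (Z)-2-methylbut-2-enoate, coming back at angelate 34.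

**Further compounds**
F1 | step 16 | (2S,3S)-2-{3-[(TBDPS)oxy]prop-1-en-2-yl}-3-[(4S)-2,2-dimethyl-1,3-dioxolan-4-yl]-3-methylpent-4-en-1-ol | OC[C@@H](C(=C)CO[Si](c1ccccc1)(c1ccccc1)C(C)(C)C)[C@](C)(C=C)[C@H]1COC(C)(C)O1
F2 | step 16 | (2S,3S)-2-{3-[(TBDPS)oxy]prop-1-en-2-yl}-3-[(4S)-2,2-dimethyl-1,3-dioxolan-4-yl]-3-methylpent-4-enal | O=C[C@@H](C(=C)CO[Si](c1ccccc1)(c1ccccc1)C(C)(C)C)[C@](C)(C=C)[C@H]1COC(C)(C)O1
F3 | step 16 | C6 epimer mixture of 24 (methyl (2E,5S,6S)-4-hydroxy compound, C4 of the chain undefined) | COC(=O)/C(CO[Si](C)(C)C(C)(C)C)=C/C(O)[C@@H](C(=C)CO[Si](c1ccccc1)(c1ccccc1)C(C)(C)C)[C@](C)(C=C)[C@H]1COC(C)(C)O1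
F4 | step 22 | methyl (2Z,4R,5S,6S)-4-[(TBS)oxy]-5-{3-[(TBDPS)oxy]prop-1-en-2-yl}-6-[(4S)-2,2-dimethyl-1,3-dioxolan-4-yl]-6-methyl-2-[(trimethylsilyl)methyl]octa-2,7-dienoate | COC(=O)/C(C[Si](C)(C)C)=C/[C@@H](O[Si](C)(C)C(C)(C)C)[C@@H](C(=C)CO[Si](c1ccccc1)(c1ccccc1)C(C)(C)C)[C@](C)(C=C)[C@H]1COC(C)(C)O1
F5 | step 22 | methyl (2Z,4R,5S,6S,7S)-4-[(TBS)oxy]-5-{3-[(TBDPS)oxy]prop-1-en-2-yl}-6-ethenyl-7,8-dihydroxy-6-methyl-2-[(trimethylsilyl)methyl]oct-2-enoate | COC(=O)/C(C[Si](C)(C)C)=C/[C@@H](O[Si](C)(C)C(C)(C)C)[C@@H](C(=C)CO[Si](c1ccccc1)(c1ccccc1)C(C)(C)C)[C@](C)(C=C)[C@H](O)CO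
F6 | step 22 | methyl (2Z,4R,5S,6S,7S)-4-[(TBS)oxy]-5-{3-[(TBDPS)oxy]prop-1-en-2-yl}-6-ethenyl-7-hydroxy-6-methyl-8-oxo-2-[(trimethylsilyl)methyl]oct-2-enoate | COC(=O)/C(C[Si](C)(C)C)=C/[C@@H](O[Si](C)(C)C(C)(C)C)[C@@H](C(=C)CO[Si](c1ccccc1)(c1ccccc1)C(C)(C)C)[C@](C)(C=C)[C@H](O)C=O
F7 | step 23 | 9-O-{2-[bis(2,2,2-trifluoroethoxy)phosphoryl]propanoyl} derivative of 31 (both epimers at the phosphonate carbon) | C=C[C@]1(C)[C@H](OC(=O)C(C)P(=O)(OCC(F)(F)F)OCC(F)(F)F)[C@@H]2OC(=O)C(=C)[C@@H]2[C@@H](O[Si](C)(C)C(C)(C)C)[C@H]1C(=C)CO[Si](c1ccccc1)(c1ccccc1)C(C)(C)C
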